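**Retrosynthetic overview**

1. Numbering: lactone O1–C2(=O)–C3(Me)=C4–C5, exocyclic C6, C7(Me), ring A C8–C9–C10–C11(Me)–C12(spiro), ring B C12–C13–C14=C15(Me)–C16(O-acyl)–C17. The strategy rests on the adjacent pair C11 (methyl-bearing methine) and C12 (spiro quaternary carbon) of ring A, with the C13 arm trans to the C11 methyl.
2. Key disconnection: C11–CH3 and C12–C13 are made in one flask by enantioselective copper-catalysed methyl addition to 2-allylcyclopent-2-enone and trans alkylation of the enolate with (Z)-1-bromo-3-iodobut-2-ene.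
3. Ring B: C15–C16 by Nozaki–Hiyama–Kishi cyclisation of the C16 aldehyde (from the allyl arm) onto the C15 vinyl iodide.
4. Side chain: C8 ketone transposed to a C10 allylic alcohol (Saegusa–Ito, epoxidation, Wharton); C7–C8 by Ireland–Claisen of the C10 propionate; C5=C6 by silyloxyfuran aldol and elimination; C16 ester last.
5. Ring order: ring A (from cyclopentenone) → ring B (step 7) → butenolide ring brought in intact (step 18).

Key step: step 5

Assumption: the sense of induction of the ferrocenyl diphosphine on this 2-substituted enone is fixed in a test run and the antipode that gives 11S is used. TBS = tert-butyldimethylsilyl, TMS = trimethylsilyl; the C5=C6 bond of the target is Z (C7 cis to O1).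

**Route**

Step 1
Reactants: 1 cyclopent-2-en-1-one
Product: 2 2-iodocyclopent-2-en-1-one
Conditions: I2, pyridine/CH2Cl2 (1:1), 0 °C → rt
Reagents that add atoms: iodine, II
Why: α-Iodination of an enone by a Baylis–Hillman-type sequence (conjugate addition of pyridine, iodination of the enolate, E1cB loss of pyridine), the standard entry to 2-iodoenones.

Step 2
Reactants: 2 2-iodocyclopent-2-en-1-one; 3 allyltributylstannane
Product: 4 2-allylcyclopent-2-en-1-one
Conditions: PdCl2(PhCN)2 (5 mol %), AsPh3 (10 mol %), CuI (10 mol %), NMP, rt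
Reagents that add atoms: allyltributylstannane (3), C=CC[Sn](CCCC)(CCCC)CCCC
Why: Stille coupling of an α-iodoenone, in which zerovalent palladium inserts into the C–I bond, allyl is transferred from tin (helped by AsPh3 and CuI) and reductive elimination at room temperature leaves the skipped diene unconjugated.

Step 3
Reactants: 5 but-2-yn-1-ol
Product: 7 (Z)-3-iodobut-2-en-1-ol, via alkenylalanate 6 (not isolated)
Conditions: NaAlH2(OCH2CH2OCH3)2, THF, 0 °C → rt; then I2, THF, −78 → 0 °C
Reagents that add atoms: iodine, II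
Why: Alkoxide-directed trans-hydroalumination of the propargylic alcohol places aluminium on C3 in a five-membered alanate, and iodinolysis of the C–Al bond with retention gives the vinyl iodide with I cis to CH2OH.

Step 4
Reactants: 7 (Z)-3-iodobut-2-en-1-ol
Product: 8 (Z)-1-bromo-3-iodobut-2-ene
Conditions: PBr3, pyridine (cat.), Et2O, 0 °C
Reagents that add atoms: phosphorus tribromide, BrP(Br)Br
Why: SN2 displacement of the bromophosphite of a primary allylic alcohol, which touches neither the vinyl iodide nor the alkene geometry.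

Step 5
Reactants: 4 2-allylcyclopent-2-en-1-one; 9 methylmagnesium bromide; 8 (Z)-1-bromo-3-iodobut-2-ene
Product: 11 (2R,3S)-2-allyl-2-[(Z)-3-iodobut-2-en-1-yl]-3-methylcyclopentan-1-one, via magnesium enolate 10 (not isolated)
Conditions: CuBr·SMe2 (5 mol %), the appropriate enantiomer of 1-[2-(diphenylphosphino)ferrocenyl]ethyldicyclohexylphosphine (Josiphos, 6 mol %), 9 added slowly, tBuOMe, −78 °C; then 8, HMPA (or DMPU), −78 °C → rt
Reagents that add atoms: methylmagnesium bromide (9), C[Mg]Br; (Z)-1-bromo-3-iodobut-2-ene (8), BrC/C=C(/C)I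
Why: The ligand-bound methylcopper species (monovalent copper) forms a π-complex with the C11=C12 bond of 4, oxidative addition gives a trivalent copper σ-complex at C11, reductive elimination forms C11–CH3 and releases magnesium enolate 10, and 10 is C-alkylated at C12 by the primary allylic bromide 8 in an SN2 step that forms C12–C13. The closest known reaction type is the copper/ferrocenyl-diphosphine-catalysed enantioselective conjugate addition of Grignard reagents to cyclic enones with alkylative trapping of the magnesium enolate, which extends to 2-substituted enones although these react more slowly and less selectively than the parent enones. No ring is closed. C11 (S) is controlled by the catalyst, whose chiral pocket selects one enone face for methyl transfer, and C12 is controlled by the substrate, since the planar tetrasubstituted enolate is attacked on the face opposite the adjacent C11 methyl, which puts the C13 arm trans and the allyl arm (C17) cis to that methyl. The step needs 1,4- over 1,2-addition (copper catalysis, slow Grignard addition in the cold), C- over O-alkylation and SN2 over SN2′ attack (magnesium counter-ion, unhindered CH2Br terminus, HMPA to loosen aggregates) and an intact vinyl iodide (MeMgBr is used up before 8 enters and does not exchange with a vinyl iodide at low temperature). The enolate regiochemistry is fixed by the conjugate addition itself, so only C12 is alkylated.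

Step 6
Reactants: 11 (2R,3S)-2-allyl-2-[(Z)-3-iodobut-2-en-1-yl]-3-methylcyclopentan-1-one
Product: 12 2-[(1S,2S)-1-[(Z)-3-iodobut-2-en-1-yl]-2-methyl-5-oxocyclopentyl]acetaldehyde
Conditions: OsO4 (2 mol %), NaIO4, 2,6-lutidine, dioxane/H2O (3:1), rt
Reagents that add atoms: osmium tetroxide, O=[Os](=O)(=O)=O (catalytic oxygen carrier); sodium periodate, [Na+].[O-]I(=O)(=O)=O (terminal oxygen source)
Why: Lemieux–Johnson cleavage, in which the monosubstituted allyl alkene is dihydroxylated far faster than the trisubstituted, iodine-deactivated alkene and periodate cleaves the diol to the C16 aldehyde.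

Step 7
Reactants: 12 2-[(1S,2S)-1-[(Z)-3-iodobut-2-en-1-yl]-2-methyl-5-oxocyclopentyl]acetaldehyde
Product: 13 (4S,5S,9S)-9-hydroxy-4,8-dimethylspiro[4.5]dec-7-en-1-one
Conditions: CrCl2 (5 equiv), NiCl2 (2 mol %), degassed DMF, rt, 0.01 M
Reagents that add atoms: none
Why: Nozaki–Hiyama–Kishi cyclisation, in which zerovalent nickel inserts into the C15–I bond with retention, transmetalation gives the alkenyl trivalent chromium species and this adds to the aldehyde (not to the hindered C8 ketone) to close ring B; the C16 hydroxyl should arise cis to C8, because the chromium-bound oxygen sits pseudoaxial in a half-chair transition state, syn to the axial C12 substituent, a place better taken by the flat C8 carbonyl (which can also ligate chromium) than by the C11 methine.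

Step 8
Reactants: 13 (4S,5S,9S)-9-hydroxy-4,8-dimethylspiro[4.5]dec-7-en-1-one
Product: 14 (4S,5S,9S)-9-(TBS-oxy)-4,8-dimethylspiro[4.5]dec-7-en-1-one
Conditions: TBSOTf, 2,6-lutidine, CH2Cl2, −78 → 0 °C
Reagents that add atoms: tert-butyldimethylsilyl trifluoromethanesulfonate, CC(C)(C)[Si](C)(C)OS(=O)(=O)C(F)(F)F
Why: Silylation of the hindered secondary allylic alcohol with the silyl triflate, under conditions (lutidine, low temperature) that do not enolise the C8 ketone.

Step 9
Reactants: 14 (4S,5S,9S)-9-(TBS-oxy)-4,8-dimethylspiro[4.5]dec-7-en-1-one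
Product: 16 (4S,5S,9S)-9-(TBS-oxy)-4,8-dimethylspiro[4.5]deca-2,7-dien-1-one, via trimethylsilyl enol ether 15 (not isolated)
Conditions: TMSOTf, Et3N, CH2Cl2, 0 °C; then Pd(OAc)2 (1.1 equiv), MeCN, rt
Reagents that add atoms: none
Why: Saegusa–Ito oxidation, in which the silyl enol ether can only form toward C9 because C12 is quaternary and divalent palladium gives the C9-palladated ketone that loses the C10 hydrogen by β-hydride elimination to give the C9=C10 enone.

Step 10
Reactants: 16 (4S,5S,9S)-9-(TBS-oxy)-4,8-dimethylspiro[4.5]deca-2,7-dien-1-one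
Product: 17 (2S,3S,4R,5S,9S)-9-(TBS-oxy)-2,3-epoxy-4,8-dimethylspiro[4.5]dec-7-en-1-one
Conditions: H2O2 (30 % aq.), NaOH (cat.), MeOH, −10 → 0 °C
Reagents that add atoms: hydrogen peroxide, OO
Why: Weitz–Scheffer epoxidation, in which hydroperoxide adds to C10 on the face opposite the adjacent C11 methyl and the enolate closes the epoxide on that face (C9 and C10 set by the substrate, epoxide trans to the methyl), while catalytic base in the cold avoids γ-deprotonation at C11.

Step 11
Reactants: 17 (2S,3S,4R,5S,9S)-9-(TBS-oxy)-2,3-epoxy-4,8-dimethylspiro[4.5]dec-7-en-1-one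
Product: 18 (1R,2R,5R,9S)-9-(TBS-oxy)-1,8-dimethylspiro[4.5]deca-3,7-dien-2-ol
Conditions: N2H4·H2O, AcOH (cat.), MeOH, 0 °C → rt
Reagents that add atoms: none
Why: Wharton transposition, in which the epoxy hydrazone opens to an allylic diazene that loses N2, moving the alkene to C8=C9 and leaving the C10–O bond and its configuration (O trans to the C11 methyl) untouched.

Step 12
Reactants: 18 (1R,2R,5R,9S)-9-(TBS-oxy)-1,8-dimethylspiro[4.5]deca-3,7-dien-2-ol; 19 propanoic anhydride
Product: 20 (1R,2R,5R,9S)-9-(TBS-oxy)-1,8-dimethylspiro[4.5]deca-3,7-dien-2-yl propanoate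
Conditions: Et3N, DMAP (cat.), CH2Cl2, 0 °C → rt
Reagents that add atoms: propanoic anhydride (19), CCC(=O)OC(=O)CC
Why: DMAP-catalysed acylation of the secondary allylic alcohol, with retention at C10.

Step 13
Reactants: 20 (1R,2R,5R,9S)-9-(TBS-oxy)-1,8-dimethylspiro[4.5]deca-3,7-dien-2-yl propanoate
Product: 24 (2S)-2-[(1R,4S,5S,9S)-9-(TBS-oxy)-4,8-dimethylspiro[4.5]deca-2,7-dien-1-yl]propanoic acid, via lithium enolate 21 (not isolated), via silyl ketene acetal 22 (not isolated), via trimethylsilyl ester 23 (not isolated)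
Conditions: LDA, THF/HMPA (4:1), −78 °C; TMSCl/Et3N, −78 °C → rt then 60 °C; aq. NaOH then acidify to pH 4
Reagents that add atoms: none
Why: Ireland–Claisen rearrangement, in which enolisation in THF/HMPA gives the ketene acetal with the C7 methyl cis to OSi, the suprafacial [3,3] shift forms C7–C8 on the ring A face that carried the C10 oxygen (C8 side chain trans to the C11 methyl), and the boat transition state expected for a cyclopentenyl ester (the chair would push the silyloxy group under ring A against C13) should give 7S.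

Step 14
Reactants: 24 (2S)-2-[(1R,4S,5S,9S)-9-(TBS-oxy)-4,8-dimethylspiro[4.5]deca-2,7-dien-1-yl]propanoic acid
Product: 25 (2S)-2-[(1R,4S,5S,9S)-9-(TBS-oxy)-4,8-dimethylspiro[4.5]dec-7-en-1-yl]propanoic acid
Conditions: TsNHNH2, NaOAc, DME/H2O (1:1), reflux
Reagents that add atoms: none
Why: Diimide reduction by concerted syn hydrogen transfer, which takes the strained cis-disubstituted C9=C10 bond much faster than the trisubstituted C14=C15 bond and causes no allylic C–O hydrogenolysis.

Step 15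
Reactants: 25 (2S)-2-[(1R,4S,5S,9S)-9-(TBS-oxy)-4,8-dimethylspiro[4.5]dec-7-en-1-yl]propanoic acid
Product: 26 (2S)-2-[(1R,4S,5S,9S)-9-(TBS-oxy)-4,8-dimethylspiro[4.5]dec-7-en-1-yl]propan-1-ol
Conditions: LiAlH4, THF, 0 → 40 °C
Reagents that add atoms: none
Why: Hydride reduction of the carboxylic acid to the primary alcohol, in which the carboxylate protects C7 from epimerisation and the silyl ether and alkene are inert.

Step 16
Reactants: 26 (2S)-2-[(1R,4S,5S,9S)-9-(TBS-oxy)-4,8-dimethylspiro[4.5]dec-7-en-1-yl]propan-1-ol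
Product: 27 (2S)-2-[(1R,4S,5S,9S)-9-(TBS-oxy)-4,8-dimethylspiro[4.5]dec-7-en-1-yl]propanal
Conditions: Dess–Martin periodinane, NaHCO3, CH2Cl2, 0 °C → rt
Reagents that add atoms: none
Why: Dess–Martin oxidation under buffered, non-basic conditions gives the α-branched C6 aldehyde without epimerising C7, and the aldehyde is used at once.

Step 17
Reactants: 28 3-methylfuran-2(5H)-one
Product: 29 tert-butyldimethyl[(3-methylfuran-2-yl)oxy]silane
Conditions: TBSOTf, Et3N, CH2Cl2, 0 °C
Reagents that add atoms: tert-butyldimethylsilyl trifluoromethanesulfonate, CC(C)(C)[Si](C)(C)OS(=O)(=O)C(F)(F)F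
Why: Soft enolisation and O-silylation of the butenolide, driven by formation of the aromatic 2-silyloxyfuran.

Step 18
Reactants: 27 (2S)-2-[(1R,4S,5S,9S)-9-(TBS-oxy)-4,8-dimethylspiro[4.5]dec-7-en-1-yl]propanal; 29 tert-butyldimethyl[(3-methylfuran-2-yl)oxy]silane
Product: 30 5-{(2S)-1-hydroxy-2-[(1R,4S,5S,9S)-9-(TBS-oxy)-4,8-dimethylspiro[4.5]dec-7-en-1-yl]propyl}-3-methylfuran-2(5H)-one (mixture at C5 and C6)
Conditions: BF3·OEt2 (1.1 equiv), CH2Cl2, −78 °C; sat. aq. NaHCO3
Reagents that add atoms: silyloxyfuran 29, Cc1ccoc1O[Si](C)(C)C(C)(C)C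
Why: Vinylogous Mukaiyama aldol, in which the silyloxyfuran attacks the BF3-activated aldehyde through C5 under acidic, non-enolising conditions that keep C7, and the two new centres (C5, C6) are removed in the next step and need no control.

Step 19
Reactants: 30 5-{(2S)-1-hydroxy-2-[(1R,4S,5S,9S)-9-(TBS-oxy)-4,8-dimethylspiro[4.5]dec-7-en-1-yl]propyl}-3-methylfuran-2(5H)-one
Product: 32 (5Z)-5-{(2S)-2-[(1R,4S,5S,9S)-9-(TBS-oxy)-4,8-dimethylspiro[4.5]dec-7-en-1-yl]propylidene}-3-methylfuran-2(5H)-one, via mesylate 31 (not isolated)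
Conditions: MsCl, Et3N, CH2Cl2, −20 → 0 °C; then DBU, 0 °C
Reagents that add atoms: none
Why: Mesylation and E1cB elimination through the 2-oxidofuran (deprotonation at C5) form C5=C6 from both aldol diastereomers, the Z isomer (C7 cis to O1) being favoured because the E isomer suffers allylic strain between C7 and C4–H, and the short, cold exposure to base spares the C7 hydrogen.

Step 20
Reactants: 32 (5Z)-5-{(2S)-2-[(1R,4S,5S,9S)-9-(TBS-oxy)-4,8-dimethylspiro[4.5]dec-7-en-1-yl]propylidene}-3-methylfuran-2(5H)-one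
Product: 33 (5Z)-5-{(2S)-2-[(1R,4S,5S,9S)-9-hydroxy-4,8-dimethylspiro[4.5]dec-7-en-1-yl]propylidene}-3-methylfuran-2(5H)-one
Conditions: HF·pyridine, pyridine/THF, 0 °C → rt
Reagents that add atoms: none
Why: Fluoride-driven cleavage of the Si–O bond under buffered acidic conditions that the alkylidene butenolide tolerates.

Step 21
Reactants: 33 (5Z)-5-{(2S)-2-[(1R,4S,5S,9S)-9-hydroxy-4,8-dimethylspiro[4.5]dec-7-en-1-yl]propylidene}-3-methylfuran-2(5H)-one; 34 3-phenylpropanoyl chloride
Product: 35 (5Z)-3-methyl-5-{(2S)-2-[(1R,4S,5S,9S)-4,8-dimethyl-9-(3-phenylpropanoyloxy)spiro[4.5]dec-7-en-1-yl]propylidene}furan-2(5H)-one (target CNP0260277.1)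
Conditions: pyridine, DMAP (cat.), CH2Cl2, 0 °C → rt
Reagents that add atoms: 3-phenylpropanoyl chloride (34), O=C(Cl)CCc1ccccc1
Why: DMAP-catalysed O-acylation of the secondary allylic alcohol with retention at C16, under mild conditions that leave the butenolide alone.

**Compound list**

1 | cyclopent-2-en-1-one | O=C1C=CCC1 | starting material
2 | 2-iodocyclopent-2-en-1-one | O=C1C(I)=CCC1 | intermediate
3 | allyltributylstannane | C=CC[Sn](CCCC)(CCCC)CCCC | starting material
4 | 2-allylcyclopent-2-en-1-one | C=CCC1=CCCC1=O | intermediate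
5 | but-2-yn-1-ol | CC#CCO | starting material
6 | sodium alkenylalanate (five-membered oxaaluminate, Al on C3) | CC1=CCO[Al-]1(OCCOC)OCCOC.[Na+] | intermediate
7 | (Z)-3-iodobut-2-en-1-ol | OC/C=C(/C)I | intermediate
8 | (Z)-1-bromo-3-iodobut-2-ene | BrC/C=C(/C)I | intermediate
9 | methylmagnesium bromide | C[Mg]Br | starting material
10 | bromomagnesium (3S)-2-allyl-3-methylcyclopent-1-en-1-olate | Br[Mg]OC1=C(CC=C)[C@@H](C)CC1 | intermediate
11 | (2R,3S)-2-allyl-2-[(Z)-3-iodobut-2-en-1-yl]-3-methylcyclopentan-1-one | O=C1CC[C@H](C)[C@@]1(CC=C)C/C=C(/C)I | intermediate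
12 | 2-[(1S,2S)-1-[(Z)-3-iodobut-2-en-1-yl]-2-methyl-5-oxocyclopentyl]acetaldehyde | O=C1CC[C@H](C)[C@@]1(CC=O)C/C=C(/C)I | intermediate
13 | (4S,5S,9S)-9-hydroxy-4,8-dimethylspiro[4.5]dec-7-en-1-one | O=C1CC[C@H](C)[C@@]12CC=C(C)[C@@H](O)C2 | intermediate
14 | (4S,5S,9S)-9-(TBS-oxy)-4,8-dimethylspiro[4.5]dec-7-en-1-one | O=C1CC[C@H](C)[C@@]12CC=C(C)[C@@H](O[Si](C)(C)C(C)(C)C)C2 | intermediate
15 | (4S,5S,9S)-9-(TBS-oxy)-4,8-dimethyl-1-(TMS-oxy)spiro[4.5]deca-1,7-diene | C[Si](C)(C)OC1=CC[C@H](C)[C@@]12CC=C(C)[C@@H](O[Si](C)(C)C(C)(C)C)C2 | intermediate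
16 | (4S,5S,9S)-9-(TBS-oxy)-4,8-dimethylspiro[4.5]deca-2,7-dien-1-one | O=C1C=C[C@H](C)[C@@]12CC=C(C)[C@@H](O[Si](C)(C)C(C)(C)C)C2 | intermediate
17 | (2S,3S,4R,5S,9S)-9-(TBS-oxy)-2,3-epoxy-4,8-dimethylspiro[4.5]dec-7-en-1-one (epoxide trans to the C11 methyl) | O=C1[C@H]3O[C@H]3[C@H](C)[C@@]12CC=C(C)[C@@H](O[Si](C)(C)C(C)(C)C)C2 | intermediate
18 | (1R,2R,5R,9S)-9-(TBS-oxy)-1,8-dimethylspiro[4.5]deca-3,7-dien-2-ol | O[C@@H]1C=C[C@]2(CC=C(C)[C@@H](O[Si](C)(C)C(C)(C)C)C2)[C@H]1C | intermediate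
19 | propanoic anhydride | CCC(=O)OC(=O)CC | starting material
20 | (1R,2R,5R,9S)-9-(TBS-oxy)-1,8-dimethylspiro[4.5]deca-3,7-dien-2-yl propanoate | CCC(=O)O[C@@H]1C=C[C@]2(CC=C(C)[C@@H](O[Si](C)(C)C(C)(C)C)C2)[C@H]1C | intermediate
21 | lithium enolate of 20 (C7 methyl cis to OLi) | C/C=C(\O[Li])O[C@@H]1C=C[C@]2(CC=C(C)[C@@H](O[Si](C)(C)C(C)(C)C)C2)[C@H]1C | intermediate
22 | trimethylsilyl ketene acetal of 20 (C7 methyl cis to OSiMe3) | C/C=C(\O[Si](C)(C)C)O[C@@H]1C=C[C@]2(CC=C(C)[C@@H](O[Si](C)(C)C(C)(C)C)C2)[C@H]1C | intermediate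
23 | trimethylsilyl (2S)-2-[(1R,4S,5S,9S)-9-(TBS-oxy)-4,8-dimethylspiro[4.5]deca-2,7-dien-1-yl]propanoate | C[Si](C)(C)OC(=O)[C@@H](C)[C@H]1C=C[C@H](C)[C@@]12CC=C(C)[C@@H](O[Si](C)(C)C(C)(C)C)C2 | intermediate
24 | (2S)-2-[(1R,4S,5S,9S)-9-(TBS-oxy)-4,8-dimethylspiro[4.5]deca-2,7-dien-1-yl]propanoic acid | OC(=O)[C@@H](C)[C@H]1C=C[C@H](C)[C@@]12CC=C(C)[C@@H](O[Si](C)(C)C(C)(C)C)C2 | intermediate
25 | (2S)-2-[(1R,4S,5S,9S)-9-(TBS-oxy)-4,8-dimethylspiro[4.5]dec-7-en-1-yl]propanoic acid | OC(=O)[C@@H](C)[C@H]1CC[C@H](C)[C@@]12CC=C(C)[C@@H](O[Si](C)(C)C(C)(C)C)C2 | intermediate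
26 | (2S)-2-[(1R,4S,5S,9S)-9-(TBS-oxy)-4,8-dimethylspiro[4.5]dec-7-en-1-yl]propan-1-ol | OC[C@@H](C)[C@H]1CC[C@H](C)[C@@]12CC=C(C)[C@@H](O[Si](C)(C)C(C)(C)C)C2 | intermediate
27 | (2S)-2-[(1R,4S,5S,9S)-9-(TBS-oxy)-4,8-dimethylspiro[4.5]dec-7-en-1-yl]propanal | O=C[C@@H](C)[C@H]1CC[C@H](C)[C@@]12CC=C(C)[C@@H](O[Si](C)(C)C(C)(C)C)C2 | intermediate
28 | 3-methylfuran-2(5H)-one | CC1=CCOC1=O | starting material
29 | tert-butyldimethyl[(3-methylfuran-2-yl)oxy]silane | Cc1ccoc1O[Si](C)(C)C(C)(C)C | intermediate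
30 | 5-{(2S)-1-hydroxy-2-[(1R,4S,5S,9S)-9-(TBS-oxy)-4,8-dimethylspiro[4.5]dec-7-en-1-yl]propyl}-3-methylfuran-2(5H)-one (mixture at C5 and C6) | CC1=CC(OC1=O)C(O)[C@@H](C)[C@H]1CC[C@H](C)[C@@]12CC=C(C)[C@@H](O[Si](C)(C)C(C)(C)C)C2 | intermediate
31 | methanesulfonate of 30 | CC1=CC(OC1=O)C(OS(C)(=O)=O)[C@@H](C)[C@H]1CC[C@H](C)[C@@]12CC=C(C)[C@@H](O[Si](C)(C)C(C)(C)C)C2 | intermediate
32 | (5Z)-5-{(2S)-2-[(1R,4S,5S,9S)-9-(TBS-oxy)-4,8-dimethylspiro[4.5]dec-7-en-1-yl]propylidene}-3-methylfuran-2(5H)-one | CC1=C/C(=C/[C@@H](C)[C@H]2CC[C@H](C)[C@@]23CC=C(C)[C@@H](O[Si](C)(C)C(C)(C)C)C3)OC1=O | intermediate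
33 | (5Z)-5-{(2S)-2-[(1R,4S,5S,9S)-9-hydroxy-4,8-dimethylspiro[4.5]dec-7-en-1-yl]propylidene}-3-methylfuran-2(5H)-one | CC1=C/C(=C/[C@@H](C)[C@H]2CC[C@H](C)[C@@]23CC=C(C)[C@@H](O)C3)OC1=O | intermediate
34 | 3-phenylpropanoyl chloride | O=C(Cl)CCc1ccccc1 | starting material
35 | (5Z)-3-methyl-5-{(2S)-2-[(1R,4S,5S,9S)-4,8-dimethyl-9-(3-phenylpropanoyloxy)spiro[4.5]dec-7-en-1-yl]propylidene}furan-2(5H)-one; in the route numbering 7S,8R,11S,12S,16S | CC1=C/C(=C/[C@@H](C)[C@H]2CC[C@H](C)[C@@]23CC=C(C)[C@@H](OC(=O)CCc2ccccc2)C3)OC1=O | target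

**Step count**

Total steps: 21. Longest linear sequence: 18 (steps 1, 2, 5–16, 18–21).

**Steps most likely to fail, with fallbacks**

Step 5. The 2-substituted cyclopentenone may give insufficient enantio-induction, and the hindered tetrasubstituted magnesium enolate may be alkylated sluggishly (proton quench or O-alkylation competing). The fallback sets out from 1 and 9 and comes back at 11; it builds the quaternary centre by two successive alkylations, so the asymmetric step runs on the parent enone. The same copper/ferrocenyl diphosphine system, using the ligand enantiomer that gives the S adduct, adds 9 to 1, and the enolate, bromomagnesium (3S)-3-methylcyclopent-1-en-1-olate F1, is trapped with allyl iodide and HMPA to give the trans ketone (2R,3S)-2-allyl-3-methylcyclopentan-1-one F2. Thermodynamic silylation (TMSCl, NaI, Et3N, MeCN) gives the more substituted silyl enol ether {[(3S)-2-allyl-3-methylcyclopent-1-en-1-yl]oxy}trimethylsilane F3. MeLi in THF frees lithium (3S)-2-allyl-3-methylcyclopent-1-en-1-olate F4, which is alkylated by 8 (HMPA, −78 → 0 °C) on the face opposite the C11 methyl to return 11.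

Step 7. Facial selectivity at the aldehyde may be poor in the ring B closure, giving the C16 epimer as well. The fallback sets out from 12 and comes back at 13; it replaces substrate control by reagent control. The cyclisation is run as in step 7 whatever its selectivity, and the mixture of 13 and its epimer (4S,5S,9R)-9-hydroxy-4,8-dimethylspiro[4.5]dec-7-en-1-one F5 is oxidised with MnO2 (allylic alcohol only) to (4S,5S)-4,8-dimethylspiro[4.5]dec-7-ene-1,9-dione F6. Corey–Bakshi–Shibata reduction with (R)-2-methyl-CBS-oxazaborolidine and catecholborane in toluene at −78 °C should reduce the enone carbonyl before the α-quaternary cyclopentanone and, with the C15 alkenyl arm as the large group, give 16S, that is 13.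

Step 13. C7 selectivity may be lost through mixed ketene acetal geometry or competition between chair and boat transition states. The fallback sets out from 18 and comes back at 24; it sets C8 by a Claisen rearrangement without a C7 centre and then sets C7 by an oxazolidinone auxiliary.
- Johnson–Claisen rearrangement of 18 (triethyl orthoacetate, cat. propanoic acid, 140 °C) gives ethyl 2-[(1S,4S,5S,9S)-9-(TBS-oxy)-4,8-dimethylspiro[4.5]deca-2,7-dien-1-yl]acetate F7.
- LiOH in THF/H2O gives 2-[(1S,4S,5S,9S)-9-(TBS-oxy)-4,8-dimethylspiro[4.5]deca-2,7-dien-1-yl]acetic acid F8.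
- Pivaloyl chloride and Et3N give the mixed pivalic anhydride F9, which acylates lithiated (S)-4-benzyloxazolidin-2-one to give (4S)-4-benzyl-3-{2-[(1S,4S,5S,9S)-9-(TBS-oxy)-4,8-dimethylspiro[4.5]deca-2,7-dien-1-yl]acetyl}oxazolidin-2-one F10.
- NaHMDS at −78 °C gives the chelated sodium (Z)-enolate F11, and MeI adds on the face away from the benzyl group to give (4S)-4-benzyl-3-{(2S)-2-[(1R,4S,5S,9S)-9-(TBS-oxy)-4,8-dimethylspiro[4.5]deca-2,7-dien-1-yl]propanoyl}oxazolidin-2-one F12.
- LiOH/H2O2 removes the auxiliary to return 24.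

Further compounds
F1 | step 5 | bromomagnesium (3S)-3-methylcyclopent-1-en-1-olate | Br[Mg]OC1=C[C@@H](C)CC1
F2 | step 5 | (2R,3S)-2-allyl-3-methylcyclopentan-1-one | O=C1CC[C@H](C)[C@H]1CC=C
F3 | step 5 | {[(3S)-2-allyl-3-methylcyclopent-1-en-1-yl]oxy}trimethylsilane | C[Si](C)(C)OC1=C(CC=C)[C@@H](C)CC1
F4 | step 5 | lithium (3S)-2-allyl-3-methylcyclopent-1-en-1-olate | [Li]OC1=C(CC=C)[C@@H](C)CC1
F5 | step 7 | (4S,5S,9R)-9-hydroxy-4,8-dimethylspiro[4.5]dec-7-en-1-one | O=C1CC[C@H](C)[C@@]12CC=C(C)[C@H](O)C2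
F6 | step 7 | (4S,5S)-4,8-dimethylspiro[4.5]dec-7-ene-1,9-dione | O=C1CC[C@H](C)[C@@]12CC=C(C)C(=O)C2
F7 | step 13 | ethyl 2-[(1S,4S,5S,9S)-9-(TBS-oxy)-4,8-dimethylspiro[4.5]deca-2,7-dien-1-yl]acetate | CCOC(=O)C[C@H]1C=C[C@H](C)[C@@]12CC=C(C)[C@@H](O[Si](C)(C)C(C)(C)C)C2
F8 | step 13 | 2-[(1S,4S,5S,9S)-9-(TBS-oxy)-4,8-dimethylspiro[4.5]deca-2,7-dien-1-yl]acetic acid | OC(=O)C[C@H]1C=C[C@H](C)[C@@]12CC=C(C)[C@@H](O[Si](C)(C)C(C)(C)C)C2
F9 | step 13 | mixed pivalic anhydride of F8 | CC(C)(C)C(=O)OC(=O)C[C@H]1C=C[C@H](C)[C@@]12CC=C(C)[C@@H](O[Si](C)(C)C(C)(C)C)C2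
F10 | step 13 | (4S)-4-benzyl-3-{2-[(1S,4S,5S,9S)-9-(TBS-oxy)-4,8-dimethylspiro[4.5]deca-2,7-dien-1-yl]acetyl}oxazolidin-2-one | O=C(C[C@H]1C=C[C@H](C)[C@@]12CC=C(C)[C@@H](O[Si](C)(C)C(C)(C)C)C2)N1[C@@H](Cc2ccccc2)COC1=O
F11 | step 13 | sodium (Z)-enolate of F10 | [Na]O/C(=C\[C@H]1C=C[C@H](C)[C@@]12CC=C(C)[C@@H](O[Si](C)(C)C(C)(C)C)C2)N1[C@@H](Cc2ccccc2)COC1=O
F12 | step 13 | (4S)-4-benzyl-3-{(2S)-2-[(1R,4S,5S,9S)-9-(TBS-oxy)-4,8-dimethylspiro[4.5]deca-2,7-dien-1-yl]propanoyl}oxazolidin-2-one | O=C([C@@H](C)[C@H]1C=C[C@H](C)[C@@]12CC=C(C)[C@@H](O[Si](C)(C)C(C)(C)C)C2)N1[C@@H](Cc2ccccc2)COC1=O
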